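**Retrosynthetic overview**

1. The target is the 7-mono-O-methyl ether of a C2-symmetric, 2,3-cis-configured 3,3''-biflavanone; the last step methylates one of two homotopic 7-OH groups after global debenzylation.
2. The strategy rests on the C3–C3'' single bond that joins the two pyranone rings (ring C of each half) and is flanked by the C4 and C4'' carbonyl carbons. It is the central σ-bond of the diene C4=C3–C3''=C4'' of a 3,3'-bi(2H-chromene), which hydroboration anti to the C2 aryl groups and oxidation convert into both ketones with both 2,3-cis relationships.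
3. The bichromene is disconnected at C3=C4 and C3''=C4'' to a but-2-yne (C3≡C3'') bearing two 2-vinylaryl ethers. Tandem ene–yne–ene metathesis closes ring C and then ring C'' in one operation; rings A and B are bought.
4. The metathesis precursor comes from the (1S,4S)-ynediol (double Midland reduction of the ynedione) by double Mitsunobu inversion with 4,6-bis(benzyloxy)salicylaldehyde and Wittig methylenation.

Key step: step 7

Remark on the chemistry: flavanone numbering is used (O1, C2, C3, C4; doubly primed locants for the second half in the text, singly primed in names). The descriptor at C2 is R in 9–11 and S from 12 on only because the CIP rank of C3 relative to the aryl group changes; the geometry does not.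

**Route**

Step 1
Reactants: 1 acetylene (1.0 equiv); 2 4-methoxybenzaldehyde (2.0 equiv)
Product: 4 1,4-bis(4-methoxyphenyl)but-2-yne-1,4-diol (diastereomer mixture), via ethyne-1,2-diylbis(magnesium bromide) 3 (not isolated)
Conditions: acetylene (1.0 equiv) passed into EtMgBr (2.0 equiv), THF, 0 → 50 °C; then 4-methoxybenzaldehyde (2.0 equiv), 0 °C → rt; aq. NH4Cl
Reagents that add atoms: ethylmagnesium bromide, CC[Mg]Br (its MgBr ends up in intermediate 3 only; no atoms in 4)
Why: Two equivalents of EtMgBr doubly deprotonate one equivalent of acetylene to the bis(bromomagnesium) acetylide, which undergoes Grignard 1,2-addition to two equivalents of the aldehyde, one at each alkyne terminus, to give the ynediol as a mixture of racemic and meso forms, which is immaterial because both carbinols are oxidised in step 2.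

Step 2
Reactants: 4 1,4-bis(4-methoxyphenyl)but-2-yne-1,4-diol
Product: 5 1,4-bis(4-methoxyphenyl)but-2-yne-1,4-dione
Conditions: MnO2 (activated, excess), CH2Cl2, rt
Reagents that add atoms: none
Why: Heterogeneous MnO2 oxidation is selective for benzylic–propargylic alcohols and is neutral, so the ynedione, a strong Michael acceptor, is not exposed to amines or alkoxides.

Step 3
Reactants: 5 1,4-bis(4-methoxyphenyl)but-2-yne-1,4-dione
Product: 6 (1S,4S)-1,4-bis(4-methoxyphenyl)but-2-yne-1,4-diol
Conditions: (S)-Alpine-Borane (3 equiv), THF (concentrated), rt; then HOCH2CH2NH2, Et2O, 0 °C; recrystallisation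
Reagents that add atoms: none
Why: Midland reduction: hydride is transferred from the pinanyl group through a boat-like six-membered transition state in which the slim alkynyl group takes the hindered position and the aryl group the open one, so the reagent made from (−)-α-pinene should give the (S)-carbinol at both ketones, and the statistics of a double reduction push residual facial error into the meso diol, which is removed by crystallisation.

Step 4
Reactants: 7 2,4,6-trihydroxybenzaldehyde
Product: 8 2,4-bis(benzyloxy)-6-hydroxybenzaldehyde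
Conditions: BnBr (2.05 equiv), K2CO3 (2.2 equiv), DMF, rt
Reagents that add atoms: benzyl bromide, BrCc1ccccc1
Why: Williamson etherification: the 4-OH and one ortho OH are benzylated while the remaining ortho hydroxyl, held in a hydrogen bond to the aldehyde, is much less nucleophilic, so two equivalents of BnBr should stop at the mono-phenol.

Step 5
Reactants: 6 (1S,4S)-1,4-bis(4-methoxyphenyl)but-2-yne-1,4-diol; 8 2,4-bis(benzyloxy)-6-hydroxybenzaldehyde (2.4 equiv)
Product: 9 6,6'-{[(1R,4R)-1,4-bis(4-methoxyphenyl)but-2-yne-1,4-diyl]bis(oxy)}bis[2,4-bis(benzyloxy)benzaldehyde]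
Conditions: PPh3, DIAD (2.6 equiv each), PhMe, −20 → 0 °C
Reagents that add atoms: none
Why: Double Mitsunobu reaction: the acidic salicylaldehyde OH displaces each alkoxyphosphonium group by SN2 with inversion, converting the (1S,4S)-diol into the (1R,4R)-bis(aryl ether), while low temperature and a non-polar solvent hold back ionisation of the anisyl–propargyl centres and any centre that does scramble ends up mostly in the separable meso diastereomer.

Step 6
Reactants: 9 dialdehyde bis(aryl ether)
Product: 10 (1R,4R)-1,4-bis[3,5-bis(benzyloxy)-2-vinylphenoxy]-1,4-bis(4-methoxyphenyl)but-2-yne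
Conditions: Ph3PCH3Br (3.0 equiv), KOtBu (2.8 equiv), THF, 0 °C; then 9, −78 → 0 °C
Reagents that add atoms: methyltriphenylphosphonium bromide, C[P+](c1ccccc1)(c1ccccc1)c1ccccc1.[Br-]
Why: Wittig methylenation with the non-stabilised ylide converts both hindered, electron-rich aldehydes into styrenes at low temperature, where the aldehyde consumes the ylide faster than the propargylic C–H can be deprotonated, so the two stereocentres are untouched.

Step 7
Reactants: 10 (1R,4R)-1,4-bis[3,5-bis(benzyloxy)-2-vinylphenoxy]-1,4-bis(4-methoxyphenyl)but-2-yne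
Product: 11 (2R,2'R)-5,5',7,7'-tetrakis(benzyloxy)-2,2'-bis(4-methoxyphenyl)-2H,2'H-3,3'-bichromene
Conditions: second-generation Grubbs catalyst RuCl2(H2IMes)(PCy3)(=CHPh) (10 mol%), PhMe (0.005 M), 80 °C, Ar purge
Reagents that add atoms: none
Why: The catalyst loads onto one styrene to give a ruthenium benzylidene at C4, which adds across the tethered C3≡C3'' alkyne through a ruthenacyclobutene and opens to the first 2H-pyran ring (C4=C3 formed, exo-mode enyne closure, six-membered, the new carbene exocyclic on C3''); this vinylcarbene then undergoes ordinary ring-closing alkene metathesis with the second styrene, forming C3''=C4'' and the second six-membered pyran ring and releasing the metal as a methylidene, with ethylene as the only by-product. The closest known reaction type is tandem dienyne ring-closing metathesis of ene–yne–ene substrates with the alkyne in the middle, which gives 1,1'-linked bis-cycloalkenes and bis-heterocycles, together with enyne ring-closing metathesis of 2-vinylaryl propargyl ethers to 3-substituted 2H-chromenes. No stereocentre is created; the two C2 centres are spectators and are not ionised under these neutral conditions. The step needs the intramolecular relay to outrun intermolecular styrene metathesis, which high dilution and the six-membered geometry of both closures should secure, and endo closure to a seven-membered ring is disfavoured for this tether length. The ortho-alkoxy groups can hold the carbene as a chelated ortho-alkoxybenzylidene, but such chelates remain active at 80 °C.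

Step 8
Reactants: 11 (2R,2'R)-5,5',7,7'-tetrakis(benzyloxy)-2,2'-bis(4-methoxyphenyl)-2H,2'H-3,3'-bichromene
Product: 13 (2S,2'S,3R,3'R,4R,4'R)-5,5',7,7'-tetrakis(benzyloxy)-2,2'-bis(4-methoxyphenyl)-3,3'-bichromane-4,4'-diol, via 4,4'-bis(boranyl) adduct 12 (not isolated)
Conditions: 11 added to BH3·SMe2 (8 equiv), THF, 0 °C → rt; then NaOH, H2O2, 0 °C → rt; crude product kept away from acid
Reagents that add atoms: borane–dimethyl sulfide, C[S+](C)[BH3-] (boron of intermediate 12); hydrogen peroxide, OO (the two hydroxyl oxygens of 13)
Why: Hydroboration–oxidation: BH3 adds syn across each trisubstituted C3=C4 bond with boron on the less substituted benzylic carbon C4 (the terminus of the 2,3-disubstituted diene, as with β,β-disubstituted styrenes) and from the face opposite the pseudo-axial C2 aryl group, which places H on C3 anti to that aryl group and so sets both 2,3-cis relationships (3R and 3'R here, 3S after oxidation to the ketone), the excess of borane keeping the second addition intermolecular, and oxidation of C–B with retention gives the 4-ols, whose configuration is erased in step 9.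

Step 9
Reactants: 13 bis(flavan-4-ol)
Product: 14 (2S,2'S,3S,3'S)-5,5',7,7'-tetrakis(benzyloxy)-2,2'-bis(4-methoxyphenyl)-3,3'-bichromane-4,4'-dione
Conditions: DMP (3 equiv), NaHCO3, CH2Cl2, 0 °C → rt
Reagents that add atoms: none
Why: Dess–Martin oxidation under bicarbonate buffering converts both benzylic alcohols into the flavanone carbonyls without acid or base strong enough to ionise C4 or to epimerise the kinetically set C3–H centres.

Step 10
Reactants: 14 tetrabenzyl biflavanone
Product: 15 (2S,2'S,3S,3'S)-5,5',7,7'-tetrahydroxy-2,2'-bis(4-methoxyphenyl)-3,3'-bichromane-4,4'-dione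
Conditions: H2 (1 atm), Pd/C (10 wt%), EtOAc/THF, rt
Reagents that add atoms: none
Why: Catalytic hydrogenolysis cleaves the four benzyl aryl ethers under neutral conditions, while the cyclic C2–O1 benzylic ether and the aryl ketones react more slowly and should survive when the reaction is stopped at full debenzylation.

Step 11
Reactants: 15 tetraphenol
Product: 16 (2S,2'S,3S,3'S)-5,5',7-trihydroxy-7'-methoxy-2,2'-bis(4-methoxyphenyl)-3,3'-bichromane-4,4'-dione (target)
Conditions: TMSCHN2 (1.0 equiv), MeOH/PhMe, 0 °C → rt
Reagents that add atoms: (trimethylsilyl)diazomethane, C[Si](C)(C)C=[N+]=[N-]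
Why: O-Methylation with a diazoalkane under neutral conditions takes place at the acidic 7-OH (a vinylogous acid) and not at the 5-OH groups chelated to the carbonyls, and since the two 7-OH groups are homotopic one equivalent should give the mono-ether as the main component beside recovered 15 and the 7,7'-dimethyl ether, which are separated and 15 recycled, with no base present that could open ring C or epimerise C3.

**Compound list**

1 | acetylene (ethyne) | C#C | starting material
2 | 4-methoxybenzaldehyde | COc1ccc(C=O)cc1 | starting material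
3 | ethyne-1,2-diylbis(magnesium bromide) | Br[Mg]C#C[Mg]Br | intermediate (not isolated)
4 | 1,4-bis(4-methoxyphenyl)but-2-yne-1,4-diol, mixture of racemic and meso forms (no configuration assigned) | COc1ccc(cc1)C(O)C#CC(O)c1ccc(OC)cc1 | intermediate
5 | 1,4-bis(4-methoxyphenyl)but-2-yne-1,4-dione | COc1ccc(cc1)C(=O)C#CC(=O)c1ccc(OC)cc1 | intermediate
6 | (1S,4S)-1,4-bis(4-methoxyphenyl)but-2-yne-1,4-diol | COc1ccc(cc1)[C@H](O)C#C[C@@H](O)c1ccc(OC)cc1 | intermediate
7 | 2,4,6-trihydroxybenzaldehyde | O=Cc1c(O)cc(O)cc1O | starting material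
8 | 2,4-bis(benzyloxy)-6-hydroxybenzaldehyde | O=Cc1c(O)cc(OCc2ccccc2)cc1OCc1ccccc1 | intermediate
9 | 6,6'-{[(1R,4R)-1,4-bis(4-methoxyphenyl)but-2-yne-1,4-diyl]bis(oxy)}bis[2,4-bis(benzyloxy)benzaldehyde] | COc1ccc([C@H](C#C[C@H](Oc2cc(OCc3ccccc3)cc(OCc3ccccc3)c2C=O)c2ccc(OC)cc2)Oc2cc(OCc3ccccc3)cc(OCc3ccccc3)c2C=O)cc1 | intermediate
10 | (1R,4R)-1,4-bis[3,5-bis(benzyloxy)-2-vinylphenoxy]-1,4-bis(4-methoxyphenyl)but-2-yne | COc1ccc([C@H](C#C[C@H](Oc2cc(OCc3ccccc3)cc(OCc3ccccc3)c2C=C)c2ccc(OC)cc2)Oc2cc(OCc3ccccc3)cc(OCc3ccccc3)c2C=C)cc1 | intermediate (key-step precursor)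
11 | (2R,2'R)-5,5',7,7'-tetrakis(benzyloxy)-2,2'-bis(4-methoxyphenyl)-2H,2'H-3,3'-bichromene | COc1ccc([C@H]2Oc3cc(OCc4ccccc4)cc(OCc4ccccc4)c3C=C2C2=Cc3c(OCc4ccccc4)cc(OCc4ccccc4)cc3O[C@@H]2c2ccc(OC)cc2)cc1 | intermediate (key-step product)
12 | 4,4'-bis(boranyl) adduct of 11: H on C3 and C3'', BH2 on C4 and C4'', both added syn from the face opposite the C2 aryl group (drawn as the bis-monoalkylborane) | COc1ccc([C@H]2Oc3cc(OCc4ccccc4)cc(OCc4ccccc4)c3[C@H](B)[C@H]2[C@@H]2[C@@H](B)c3c(OCc4ccccc4)cc(OCc4ccccc4)cc3O[C@@H]2c2ccc(OC)cc2)cc1 | intermediate (not isolated)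
13 | (2S,2'S,3R,3'R,4R,4'R)-5,5',7,7'-tetrakis(benzyloxy)-2,2'-bis(4-methoxyphenyl)-3,3'-bichromane-4,4'-diol | COc1ccc([C@H]2Oc3cc(OCc4ccccc4)cc(OCc4ccccc4)c3[C@H](O)[C@H]2[C@@H]2[C@@H](O)c3c(OCc4ccccc4)cc(OCc4ccccc4)cc3O[C@@H]2c2ccc(OC)cc2)cc1 | intermediate
14 | (2S,2'S,3S,3'S)-5,5',7,7'-tetrakis(benzyloxy)-2,2'-bis(4-methoxyphenyl)-3,3'-bichromane-4,4'-dione | COc1ccc([C@H]2Oc3cc(OCc4ccccc4)cc(OCc4ccccc4)c3C(=O)[C@H]2[C@@H]2C(=O)c3c(OCc4ccccc4)cc(OCc4ccccc4)cc3O[C@@H]2c2ccc(OC)cc2)cc1 | intermediate
15 | (2S,2'S,3S,3'S)-5,5',7,7'-tetrahydroxy-2,2'-bis(4-methoxyphenyl)-3,3'-bichromane-4,4'-dione | COc1ccc([C@H]2Oc3cc(O)cc(O)c3C(=O)[C@H]2[C@@H]2C(=O)c3c(O)cc(O)cc3O[C@@H]2c2ccc(OC)cc2)cc1 | intermediate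
16 | (2S,2'S,3S,3'S)-5,5',7-trihydroxy-7'-methoxy-2,2'-bis(4-methoxyphenyl)-3,3'-bichromane-4,4'-dione (CNP0184936.4) | COc1ccc([C@H]2Oc3cc(O)cc(O)c3C(=O)[C@H]2[C@@H]2C(=O)c3c(O)cc(OC)cc3O[C@@H]2c2ccc(OC)cc2)cc1 | target

**Step count and risks**

Total step count: 11. Longest linear sequence: 10 steps (steps 1–3 and 5–11); step 4 is a one-step side branch.

The three steps most likely to fail:

Step 7 (tandem ene–yne–ene metathesis). The catalyst may rest as an ortho-alkoxy-chelated benzylidene on the 2,6-dioxygenated styrenes, or the crowded disubstituted vinylcarbene on C3'' formed after the first ring closure may be too slow to capture the second styrene, so that half-cyclised material and intermolecular oligomers accumulate. The fallback takes the two events apart. Setting out from 10, cross-metathesis of the internal alkyne with ethylene (same catalyst, ethylene 1 atm, PhMe, 60–80 °C), a known way to turn a 1,4-dioxygenated but-2-yne into a 2,3-disubstituted buta-1,3-diene, should give the tetraene (1R,4R)-1,4-bis[3,5-bis(benzyloxy)-2-vinylphenoxy]-1,4-bis(4-methoxyphenyl)-2,3-dimethylidenebutane F1. After isolation, F1 is closed twice by ordinary diene ring-closing metathesis under an argon purge, each styrene reacting with the adjacent 1,1-disubstituted diene terminus (the reaction type that makes 2H-chromenes from 2-vinylaryl allyl ethers). This gives bichromene 11, where the route is rejoined.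

Step 8 (hydroboration–oxidation). After the first addition, the C4-bound BH2 group can deliver its own B–H to the neighbouring C3''=C4'' bond through a five-membered ring. This internal delivery reaches the second ring on the face that carries its C2'' aryl group and would give the 2'',3''-trans half; incomplete shielding by the aryl groups would erode selectivity in the same direction. The fallback decouples the C3 configuration from the hydroboration. Setting out from 11, the hydroboration–oxidation is run as before and the product is taken on whatever its C3'' configuration, that is 13 together with its 3',4'-epimer, the (2S,2'S,3R,3'S,4R,4'S)-diol F2. Dess–Martin oxidation then gives 14 mixed with the 3'-epimeric diketone F3. Soft enolisation of the mixture (TMSOTf, Et3N, CH2Cl2, 0 °C) converges on one compound, the 4,4'-bis(trimethylsilyloxy)-3,3'-bichromene F4, in which C3 and C3'' are trigonal. Fluoride-triggered protodesilylation with an external proton source (TBAF buffered with AcOH, THF, −78 °C) protonates each C3 from the face opposite its C2 aryl group; this intermolecular kinetic protonation should give the cis,cis-diketone 14, where the route is rejoined.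

Step 5 (double Mitsunobu etherification). The alkoxyphosphonium intermediates sit on carbons that are both 4-methoxybenzylic and propargylic, so heterolysis to an ion pair can compete with direct SN2 displacement, with loss of stereochemical fidelity and attack at the alkyne terminus to give allenyl ethers. The fallback makes the aryl–oxygen bond instead of the alkyl–oxygen bond, so that the carbinol C–O bond is never broken and the configuration is retained. Setting out from ynedione 5, reduction with (R)-Alpine-Borane (from (+)-α-pinene) gives the enantiomeric diol (1R,4R)-1,4-bis(4-methoxyphenyl)but-2-yne-1,4-diol F5. Commercial 5-fluororesorcinol is benzylated (BnBr, K2CO3, DMF) to 1,3-bis(benzyloxy)-5-fluorobenzene F6, and Vilsmeier–Haack formylation (POCl3, DMF) para to one benzyloxy group gives 2,4-bis(benzyloxy)-6-fluorobenzaldehyde F7. The disodium alkoxide of F5 (NaH, DMF, 0 °C) then displaces fluoride from two equivalents of F7 by SNAr ortho to the formyl group, which should give dialdehyde 9 with retention at both carbinol carbons, where the route is rejoined.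

**Further compounds**

F1 | step 7 | (1R,4R)-1,4-bis[3,5-bis(benzyloxy)-2-vinylphenoxy]-1,4-bis(4-methoxyphenyl)-2,3-dimethylidenebutane | COc1ccc([C@H](C(=C)C(=C)[C@H](Oc2cc(OCc3ccccc3)cc(OCc3ccccc3)c2C=C)c2ccc(OC)cc2)Oc2cc(OCc3ccccc3)cc(OCc3ccccc3)c2C=C)cc1
F2 | step 8 | (2S,2'S,3R,3'S,4R,4'S)-5,5',7,7'-tetrakis(benzyloxy)-2,2'-bis(4-methoxyphenyl)-3,3'-bichromane-4,4'-diol | COc1ccc([C@H]2Oc3cc(OCc4ccccc4)cc(OCc4ccccc4)c3[C@H](O)[C@H]2[C@H]2[C@H](O)c3c(OCc4ccccc4)cc(OCc4ccccc4)cc3O[C@@H]2c2ccc(OC)cc2)cc1
F3 | step 8 | (2S,2'S,3S,3'R)-5,5',7,7'-tetrakis(benzyloxy)-2,2'-bis(4-methoxyphenyl)-3,3'-bichromane-4,4'-dione | COc1ccc([C@H]2Oc3cc(OCc4ccccc4)cc(OCc4ccccc4)c3C(=O)[C@H]2[C@H]2C(=O)c3c(OCc4ccccc4)cc(OCc4ccccc4)cc3O[C@@H]2c2ccc(OC)cc2)cc1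
F4 | step 8 | (2R,2'R)-5,5',7,7'-tetrakis(benzyloxy)-2,2'-bis(4-methoxyphenyl)-4,4'-bis(trimethylsilyloxy)-2H,2'H-3,3'-bichromene | COc1ccc([C@H]2Oc3cc(OCc4ccccc4)cc(OCc4ccccc4)c3C(O[Si](C)(C)C)=C2C2=C(O[Si](C)(C)C)c3c(OCc4ccccc4)cc(OCc4ccccc4)cc3O[C@@H]2c2ccc(OC)cc2)cc1
F5 | step 5 | (1R,4R)-1,4-bis(4-methoxyphenyl)but-2-yne-1,4-diol | COc1ccc(cc1)[C@@H](O)C#C[C@H](O)c1ccc(OC)cc1
F6 | step 5 | 1,3-bis(benzyloxy)-5-fluorobenzene | Fc1cc(OCc2ccccc2)cc(OCc2ccccc2)c1
F7 | step 5 | 2,4-bis(benzyloxy)-6-fluorobenzaldehyde | O=Cc1c(F)cc(OCc2ccccc2)cc1OCc1ccccc1
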